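(The earlier runs and the new flask were computed for an exercise, noise included.)

A small charge of free catalyst, 5.0 mM, turns the racemate into left-handed product at the expense of partner, the limiting reagent.

| setting | beta | theta | gamma | flask |
|---|---|---|---|---|
| left-handed substrate | 0.050 M | 0.050 M | 0.075 M | 0.050 M |
| right-handed substrate | 0.050 M | 0.050 M | 0.075 M | 0.050 M |
| partner | 0.028 M | 0.041 M | 0.055 M | 0.0550 M |
| free catalyst | 5 mM | 5 mM | 5 mM | 5.0 mM |
| remark | run made earlier | run made earlier | run made earlier |  |

- beta (time / min: left-handed product / %, left-handed substrate / %): 15.0: 7.3, 39.7; 30.0: 14.0, 35.9; 50.0: 14.4, 34.1; 60.0: 18.5, 32.8; 80.0: 18.4, 31.6; 90.0: 17.7, 30.6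
- theta (time / min: left-handed product / %, left-handed substrate / %): 8.00: 6.6, 43.0; 12.0: 8.0, 40.7; 20.0: 13.1, 36.3; 30.0: 15.5, 32.6; 50.0: 21.2, 29.5; 90.0: 22.6, 25.8
- gamma (time / min: left-handed product / %, left-handed substrate / %): 20.0: 11.8, 36.8; 40.0: 17.8, 30.6; 50.0: 20.2, 31.7; 80.0: 21.8, 28.4; 90.0: 19.3, 28.0

(scatter of a reading: 1 percentage point)

- free catalyst is single-handed; left-handed substrate and right-handed substrate are mirror images of each other, charged as a racemate, each of them at the stated concentration
- no earlier run changes the charge of free catalyst; that part of a forecast is a guess

* factor on the rate of making left-handed product when 30% of the left-handed substrate and right-handed substrate together are converted if partner is charged twice over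
* factor on the rate when 30% of the left-handed substrate and right-handed substrate together are converted if free catalyst is charged at 25 mM instead

The gamma run, charged with the same partner as the flask, ends by its last two readings with 56.0% of its partner in left-handed product; this share is the partner yield, the chance that one partner molecule ends as left-handed product. Counting conversion as left-handed product and keeping that yield, the flask at 30% has 2.68% of its partner left. That is a rough difference of near-equal numbers, but it puts the rate there on a thin remainder, which a larger charge widens.

The forecast keeps 0.025 M of partner at that point, against 0.00147 M here, and gives 3 for doubled partner, since the partner decay “fits first order in partner”. For 25 mM free catalyst it gives 4.8, a separate guess that takes the untested order in free catalyst as about first.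

The simulation gives 4.82 and 42.0, both larger than the forecast .

    partner + catalyst intermediate A → free catalyst + left-handed product (k = 2050 M⁻¹ h⁻¹)
    partner + catalyst intermediate B → free catalyst + right-handed product (k = 40.5 M⁻¹ h⁻¹)
    free catalyst + right-handed substrate ⇌ catalyst intermediate B (K = 6.96 M⁻¹, k = 4670 M⁻¹ h⁻¹)
    free catalyst + left-handed substrate ⇌ catalyst intermediate A (K = 8.30 M⁻¹, k = 802 M⁻¹ h⁻¹)
    partner → decomposed reagent (k = 0.0303 h⁻¹)
    2 partner → self-condensation product (k = 22.3 M⁻¹ h⁻¹)

In the flask at 25.0 h, left-handed product equals 54.0% of the partner charge, beside the 56.0% read from gamma, and self-condensation product holds 42.8%. In the 25 mM flask, 42.0 over the catalyst factor of 5.00 leaves 8.41; on a remainder of 2.68%, with catalyst intermediate A keeping its share, that reckons to 22.5% of partner left, a yield of 70.4%. In the flask, half of self-condensation was done by 0.133 h, and partner stood at 46.7% at 0.250 h. Conversion passed 30% at 1.57 h, and at 2.50 h partner stood at 1.42% and left-handed product at 29.0%.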